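**Retrosynthetic overview**
1. Target 8 is C2-symmetric, so both arms come from one alkyne, 5-ethynyl-2,2'-bithiophene 4 (from bromide 1 by Sonogashira coupling and desilylation).
2. Key disconnection: the C(sp)–C(sp3) bond between one arm and its ring carbon, made by cobalt-catalysed enantioselective syn-hydroalkynylation of the flat, achiral enyne 7 with 4. This one step joins the halves, saturates the ring and sets both stereocentres (trans, 1R,2R).
3. Enabling feature: the strained C1=C2 double bond of the four-membered carbocycle of 7, conjugated at C1 with the C≡C of the first arm. Strain drives the insertion; conjugation steers cobalt to C1 and the incoming alkynyl to the unsubstituted C2.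
4. Enyne 7 comes from cyclobutanone 5 via enol triflate 6 and Sonogashira coupling with 4.
5. Ring order: no ring is formed; both bithiophenes and the four-membered ring are bought intact, and the cyclobutene is brought to the cyclobutane level last.

Key step: step 5

Assumption: the sense of induction of the cobalt/bisphosphine catalyst cannot be predicted for this substrate, so the ligand antipode that gives (1R,2R)-8 is fixed in a pilot run; all bithienyl alkynes are handled under argon in the dark and below 60 °C.

**Route**

Step 1
Reactants: 1 5-bromo-2,2'-bithiophene; 2 ethynyltrimethylsilane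
Product: 3 5-[(trimethylsilyl)ethynyl]-2,2'-bithiophene
Conditions: PdCl2(PPh3)2 (2 mol %), CuI (4 mol %), Et3N, THF, 55 °C
Reagents that add atoms: none
Why: Sonogashira coupling of a 2-bromothiophene with a silyl-capped alkyne is routine, and the silyl cap prevents Glaser dimerisation and double coupling.

Step 2
Reactants: 3 5-[(trimethylsilyl)ethynyl]-2,2'-bithiophene
Product: 4 5-ethynyl-2,2'-bithiophene
Conditions: K2CO3 (cat.), MeOH/THF, 20 °C
Reagents that add atoms: none
Why: Base-catalysed methanolysis of the C(sp)–Si bond (protodesilylation) is mild and leaves both thiophene rings untouched.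

Step 3
Reactants: 5 cyclobutanone
Product: 6 cyclobut-1-en-1-yl trifluoromethanesulfonate
Conditions: Tf2O, 2,6-di-tert-butyl-4-methylpyridine, CH2Cl2, 0 to 20 °C; filtered through pentane, carried on as a solution
Reagents that add atoms: trifluoromethanesulfonic anhydride, O=S(=O)(OS(=O)(=O)C(F)(F)F)C(F)(F)F
Why: O-Sulfonylation of the ketone with a hindered, non-nucleophilic pyridine base (vinyl triflate synthesis) avoids a free enolate and hence aldol self-condensation of cyclobutanone.

Step 4
Reactants: 6 cyclobut-1-en-1-yl trifluoromethanesulfonate; 4 5-ethynyl-2,2'-bithiophene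
Product: 7 5-(cyclobut-1-en-1-ylethynyl)-2,2'-bithiophene
Conditions: Pd(PPh3)4 (3 mol %), CuI (5 mol %), Et3N, THF, 20 °C, degassed
Reagents that add atoms: none
Why: Sonogashira coupling of an alkenyl triflate with a terminal alkyne runs at room temperature with zerovalent palladium and CuI, which spares the strained cyclobutene.

Step 5
Reactants: 7 5-(cyclobut-1-en-1-ylethynyl)-2,2'-bithiophene; 4 5-ethynyl-2,2'-bithiophene
Product: 8 cardopatine, (1R,2R)-trans-1,2-bis[(2,2'-bithiophen-5-yl)ethynyl]cyclobutane
Conditions: Co(OAc)2 (10 mol %), (S,S)-Ph-BPE (12 mol %), Zn dust (20 mol %), THF, 30 °C, 4 added slowly by syringe pump, argon, dark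
Reagents that add atoms: none
Why: Proposed new method: the cobalt acetylide (bisphosphine)Co–C≡C–Ar, a low-valent species formed from 4 with loss of acetic acid, should insert the strained ring C1=C2 bond of 7 in a syn carbometalation that puts the alkynyl carbon on the unsubstituted C2 and cobalt on C1, where it is held as a propargyl/allenyl cobalt by the C≡C of the resident arm, and inner-sphere protonolysis of the C1–Co bond with retention by the next molecule of 4 then releases 8 and renews the acetylide, so that nothing is formed beside the product. The closest known reaction type is the cobalt-catalysed enantioselective hydroalkynylation of simple cyclobutenes by carbometalation and protonation, and the regiochemistry copies the additions of L–Cu–B(pin) and L–Cu–H to 1,3-enynes, which also place the metal on the propargylic carbon; new is a cyclobutene that is the alkene half of a conjugated enyne. No ring is closed in this step. The stereocentre at C2 is set by the chiral bisphosphine, which picks one enantiotopic face of the flat, achiral enyne in the carbometalation, and the stereocentre at C1 is set by that same event, since the C–C and C–H bonds arrive on one face and the two alkynyl arms therefore end up trans. The step needs chemoselectivity for the ring alkene over every alkyne in the flask, regioselectivity for C2, and proton delivery to C1 rather than to the far end of the allenyl system: ring strain and the unhindered C2–H terminus of the cyclobutene secure the first two, the internal alkynes are shielded by a ring on one side and a bithienyl on the other, and slow addition of 4 keeps its own dimerisation down.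

**Compound list**
1 | 5-bromo-2,2'-bithiophene | Brc1ccc(-c2cccs2)s1 | starting material
2 | ethynyltrimethylsilane | C#C[Si](C)(C)C | starting material
3 | 5-[(trimethylsilyl)ethynyl]-2,2'-bithiophene | C[Si](C)(C)C#Cc1ccc(-c2cccs2)s1 | intermediate
4 | 5-ethynyl-2,2'-bithiophene | C#Cc1ccc(-c2cccs2)s1 | intermediate
5 | cyclobutanone | O=C1CCC1 | starting material
6 | cyclobut-1-en-1-yl trifluoromethanesulfonate | O=S(=O)(OC1=CCC1)C(F)(F)F | intermediate
7 | 5-(cyclobut-1-en-1-ylethynyl)-2,2'-bithiophene | C(#CC1=CCC1)c1ccc(-c2cccs2)s1 | intermediate
8 | cardopatine, (1R,2R)-trans-1,2-bis[(2,2'-bithiophen-5-yl)ethynyl]cyclobutane | C(#C[C@@H]1CC[C@H]1C#Cc1ccc(-c2cccs2)s1)c1ccc(-c2cccs2)s1 | target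

Total steps: 5. Longest linear sequence: 4 steps (1 → 3 → 4 → 7 → 8).

**Steps most likely to fail**

Step 5 (key step). What may go wrong:
- insertion of the cobalt acetylide into C≡C bonds instead of the ring alkene (dimerisation or oligomerisation of 4);
- protonation of the propargyl/allenyl cobalt at its remote carbon or from the face away from cobalt (allene or cis isomer);
- weak enantiofacial discrimination on a flat enyne.

Fallback, known chemistry, making the same bond by radical cross-coupling; it sets out from alkyne 4 and returns to the route at target 8. Commercial meso cis-cyclobutane-1,2-dicarboxylic anhydride (O=C1OC(=O)[C@@H]2CC[C@H]12) is opened with methanol and a stoichiometric cinchona alkaloid in toluene at −55 °C, the pseudoenantiomer (quinine or quinidine) being chosen that gives (1S,2R)-2-(methoxycarbonyl)cyclobutane-1-carboxylic acid F1. N-Hydroxyphthalimide and N,N'-diisopropylcarbodiimide convert it into the redox-active ester 1-(1,3-dioxoisoindolin-2-yl) 2-methyl (1S,2R)-cyclobutane-1,2-dicarboxylate F2. Alkyne 4 is zincated with TMPZnCl·LiCl in THF to [(2,2'-bithiophen-5-yl)ethynyl]zinc chloride F3. Nickel-catalysed decarboxylative alkynylation of F2 with F3 (NiCl2·6H2O, 4,4'-dimethoxy-2,2'-bipyridine, THF/DMF, 20 °C) should give, by capture of the cyclobutyl radical trans to the ester, methyl (1R,2R)-2-[(2,2'-bithiophen-5-yl)ethynyl]cyclobutane-1-carboxylate F4; any cis isomer is removed by chromatography, which protects the enantiomeric purity. Saponification (LiOH, THF/H2O) gives (1R,2R)-2-[(2,2'-bithiophen-5-yl)ethynyl]cyclobutane-1-carboxylic acid F5; epimerisation at the carboxyl carbon does not matter, because that centre is erased next. The acid is activated as 1,3-dioxoisoindolin-2-yl (1R,2R)-2-[(2,2'-bithiophen-5-yl)ethynyl]cyclobutane-1-carboxylate F6 and alkynylated with F3 under the same nickel conditions. The planar radical should again take up the alkynyl group trans to the resident arm, so cis and trans acid converge on 8.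

Step 3. What may go wrong: evaporative loss and acid-triggered decomposition of the small, strained enol triflate, and self-condensation of cyclobutanone before O-sulfonylation.

Fallback; it sets out from 4 and 5 and returns at 7, bypassing 6. Deprotonation of 4 (n-BuLi, THF, −78 °C) gives lithium (2,2'-bithiophen-5-yl)acetylide F7. It adds to cyclobutanone 5 (CeCl3 may be added to suppress enolisation) and gives, after aqueous NH4Cl, 1-[(2,2'-bithiophen-5-yl)ethynyl]cyclobutan-1-ol F8. Syn-dehydration with Burgess reagent (methyl N-(triethylammoniumsulfonyl)carbamate, toluene, 50 °C) should give 7 without a free cyclobutyl cation.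

Step 4. What may go wrong: oxidative homocoupling of the electron-rich alkyne outrunning the cross-coupling while the triflate slowly decays.

Fallback; it sets out from 6 and returns at 7, moving the coupling bond to the arene side. Triflate 6 is coupled with an excess of ethynyltrimethylsilane 2 (Pd(PPh3)4, CuI, Et3N, THF, 20 °C) to 1-[(trimethylsilyl)ethynyl]cyclobut-1-ene F9. F9 is then joined to bromide 1 in a fluoride-promoted desilylative Sonogashira coupling (Pd(PPh3)4, CuI, CsF, DMF, 50 °C) to give 7.

**Further compounds**
F1 | step 5 | (1S,2R)-2-(methoxycarbonyl)cyclobutane-1-carboxylic acid | OC(=O)[C@H]1CC[C@H]1C(=O)OC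
F2 | step 5 | 1-(1,3-dioxoisoindolin-2-yl) 2-methyl (1S,2R)-cyclobutane-1,2-dicarboxylate | O=C(ON1C(=O)c2ccccc2C1=O)[C@H]1CC[C@H]1C(=O)OC
F3 | step 5 | [(2,2'-bithiophen-5-yl)ethynyl]zinc chloride | Cl[Zn]C#Cc1ccc(-c2cccs2)s1
F4 | step 5 | methyl (1R,2R)-2-[(2,2'-bithiophen-5-yl)ethynyl]cyclobutane-1-carboxylate | C(#C[C@@H]1CC[C@H]1C(=O)OC)c1ccc(-c2cccs2)s1
F5 | step 5 | (1R,2R)-2-[(2,2'-bithiophen-5-yl)ethynyl]cyclobutane-1-carboxylic acid | C(#C[C@@H]1CC[C@H]1C(=O)O)c1ccc(-c2cccs2)s1
F6 | step 5 | 1,3-dioxoisoindolin-2-yl (1R,2R)-2-[(2,2'-bithiophen-5-yl)ethynyl]cyclobutane-1-carboxylate | C(#C[C@@H]1CC[C@H]1C(=O)ON1C(=O)c2ccccc2C1=O)c1ccc(-c2cccs2)s1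
F7 | step 3 | lithium (2,2'-bithiophen-5-yl)acetylide | [Li]C#Cc1ccc(-c2cccs2)s1
F8 | step 3 | 1-[(2,2'-bithiophen-5-yl)ethynyl]cyclobutan-1-ol | OC1(C#Cc2ccc(-c3cccs3)s2)CCC1
F9 | step 4 | 1-[(trimethylsilyl)ethynyl]cyclobut-1-ene | C[Si](C)(C)C#CC1=CCC1
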